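The isoxazolidine is opened at O2–C3 and both side chains are removed, leaving the cyclopentane ring (C3a, C4–C6, C6a) with two vicinal cis bonds, N1–C6a and C3–C3a. A (2+2) cycloaddition of chlorosulfonyl isocyanate to cyclopentene makes both bonds at once, locks them cis through a temporary azetidinone ring and delivers C3 as an acyl carbon ready for chain attachment. The precursors are the two commercial reagents. Lipase resolution then supplies the absolute configuration, and Grignard ring opening, reductive amination, N-hydroxylation and a convex-face ionic reduction close O2–C3 with the C3 configuration set by the bicyclic shape.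

Key step: step 1

Remark on the chemistry: the resolved (1S,5R)-lactam maps C1 onto C3a (S) and C5 onto C6a (R) of the target. N-hydroxy amino ketone 24 and hemiketal 25 are ring–chain tautomers, and 25 (both C3 epimers) is taken as the isolated form. Bromide 10 is used directly after preparation because ω-bromoalkylpyridines self-quaternize on storage.

Step 1
Reactants: 1 cyclopentene; 2 chlorosulfonyl isocyanate
Product: 4 rac-cis-6-azabicyclo[3.2.0]heptan-7-one, via N-chlorosulfonyl lactam 3 (not isolated)
Conditions: ClSO2NCO, CH2Cl2, 0 °C → rt; then aq Na2SO3, NaHCO3 (pH 7–8), 0 °C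
Reagents that add atoms: none
Why: Chlorosulfonyl isocyanate is electrophilic enough to add to an unactivated alkene in a (2+2) cycloaddition, its carbon bonding to one alkene carbon in a highly asynchronous (short-lived 1,4-dipolar) pathway before nitrogen closes onto the neighbouring carbon on the same face; this is the established isocyanate–alkene β-lactam synthesis. The azetidinone ring is closed by the cycloaddition itself, suprafacially on the alkene, and a four-membered ring fused to cyclopentane can only be cis. The two new stereocenters (C1 and C5, later C3a and C6a) are therefore fixed relative to each other by the ring fusion, while their absolute sense is not controlled and the product should be racemic. No regiochemistry arises because cyclopentene is symmetric, and the only selectivity needed is N–S cleavage without lactam opening, which buffered sulfite should secure by reducing the sulfonyl chloride to a sulfinate that loses SO2 at near-neutral pH.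

Step 2
Reactants: 4 rac-cis-6-azabicyclo[3.2.0]heptan-7-one
Product: 5 (1S,5R)-6-azabicyclo[3.2.0]heptan-7-one
Conditions: immobilized Candida antarctica lipase B, H2O (1 equiv), iPr2O, 60 °C, to about half conversion; filter, concentrate filtrate
Reagents that add atoms: none
Why: Lipase-catalysed kinetic resolution by enantioselective hydrolytic ring opening, in which the enzyme should accept only the (1R,5S)-lactam and release it as the insoluble amino acid, so that the untouched (1S,5R)-enantiomer is recovered from solution; no stereocenter is formed and half of the material is sacrificed.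

Step 3
Reactants: 5 (1S,5R)-6-azabicyclo[3.2.0]heptan-7-one
Product: 6 tert-butyl (1S,5R)-7-oxo-6-azabicyclo[3.2.0]heptane-6-carboxylate
Conditions: Boc2O, DMAP (cat.), MeCN, rt
Reagents that add atoms: di-tert-butyl dicarbonate, CC(C)(C)OC(=O)OC(=O)OC(C)(C)C
Why: DMAP-catalysed N-acylation of the lactam N–H gives the imide-like N-Boc β-lactam, whose ring carbonyl is activated for nucleophilic opening, and neither stereocenter is touched.

Step 4
Reactants: 7 3-methylpyridine; 8 1,7-dibromoheptane
Product: 10 3-(8-bromooctyl)pyridine, via 3-picolyllithium 9 (not isolated)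
Conditions: LDA, THF, −78 °C; then 8 (3 equiv), −78 °C → rt
Reagents that add atoms: none
Why: Lateral lithiation of 3-picoline followed by SN2 alkylation of the picolyl anion, where excess dibromide should suppress double alkylation.

Step 5
Reactants: 6 tert-butyl (1S,5R)-7-oxo-6-azabicyclo[3.2.0]heptane-6-carboxylate; 10 3-(8-bromooctyl)pyridine
Product: 12 tert-butyl N-[(1R,2S)-2-[9-(pyridin-3-yl)nonanoyl]cyclopentyl]carbamate, via Grignard reagent 11 (not isolated)
Conditions: 10, Mg, THF, rt → 40 °C; then 6, THF, −78 → −40 °C; sat. aq NH4Cl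
Reagents that add atoms: none
Why: Grignard formation from the primary bromide and nucleophilic ring opening of the N-Boc β-lactam (acyl substitution at the strained imide carbonyl), in which the chelated adduct should either persist cold or collapse to a ketone less electrophilic than the imide, so that a second addition and enolization are avoided and the cis relationship at C1/C2 is kept.

Step 6
Reactants: 13 pent-4-yn-1-ol; 14 9-bromonon-1-ene
Product: 16 tetradec-13-en-4-yn-1-ol, via dilithiated pentynol 15 (not isolated)
Conditions: n-BuLi (2.1 equiv), THF/DMPU, −78 → 0 °C; then 14 (1.0 equiv), 0 °C → rt; H2O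
Reagents that add atoms: none
Why: Double deprotonation of the alkynol and SN2 alkylation at the more nucleophilic acetylide carbon (acetylide alkylation) by the primary bromide, whose terminal alkene is inert to the dianion.

Step 7
Reactants: 16 tetradec-13-en-4-yn-1-ol; 17 3-bromopyridine
Product: 19 14-(pyridin-3-yl)tetradec-4-yn-1-ol, via doubly borylated alkynol 18 (not isolated)
Conditions: 9-BBN (2.2 equiv), THF, 0 °C → rt; then 17, Pd(dppf)Cl2 (cat.), 3 M aq NaOH, THF, 65 °C
Reagents that add atoms: none
Why: Hydroboration followed by B-alkyl Suzuki–Miyaura coupling, in which 9-BBN adds anti-Markovnikov to the terminal alkene much faster than to the internal alkyne, a second equivalent masks the hydroxyl as its borinate (hydrolysed again in the aqueous base), and the primary alkylborane transfers its chain to 3-bromopyridine on palladium.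

Step 8
Reactants: 19 14-(pyridin-3-yl)tetradec-4-yn-1-ol
Product: 20 (4Z)-14-(pyridin-3-yl)tetradec-4-en-1-ol
Conditions: H2 (1 atm), Lindlar catalyst, quinoline, EtOAc, rt
Reagents that add atoms: none
Why: Lindlar semihydrogenation, in which syn delivery of hydrogen on the poisoned palladium surface should give the (Z)-alkene without reducing the pyridine ring.

Step 9
Reactants: 20 (4Z)-14-(pyridin-3-yl)tetradec-4-en-1-ol
Product: 21 (4Z)-14-(pyridin-3-yl)tetradec-4-enal
Conditions: Dess–Martin periodinane, CH2Cl2, 0 °C → rt
Reagents that add atoms: none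
Why: Dess–Martin oxidation of the primary alcohol to the aldehyde under non-basic conditions that should leave the (Z)-alkene in place and tolerate the pyridine.

Step 10
Reactants: 12 tert-butyl N-[(1R,2S)-2-[9-(pyridin-3-yl)nonanoyl]cyclopentyl]carbamate; 21 (4Z)-14-(pyridin-3-yl)tetradec-4-enal
Product: 23 1-[(1S,2R)-2-{[(4Z)-14-(pyridin-3-yl)tetradec-4-en-1-yl]amino}cyclopentyl]-9-(pyridin-3-yl)nonan-1-one, via primary amine trifluoroacetate 22 (not isolated)
Conditions: TFA, CH2Cl2, 0 °C → rt, evaporate; then 21 (1.0 equiv), Et3N, 4 Å MS, DCE, rt; NaBH(OAc)3, 0 °C → rt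
Reagents that add atoms: none
Why: Acidolytic Boc removal followed by reductive amination, in which the primary amine condenses with the aldehyde far faster than with its own hindered ketone and NaBH(OAc)3 reduces the iminium ion but not the ketone, while the mildly acidic medium should avoid epimerization next to the ketone.

Step 11
Reactants: 23 1-[(1S,2R)-2-{[(4Z)-14-(pyridin-3-yl)tetradec-4-en-1-yl]amino}cyclopentyl]-9-(pyridin-3-yl)nonan-1-one
Product: 25 (3aS,6aR)-3-[8-(pyridin-3-yl)octyl]-1-[(4Z)-14-(pyridin-3-yl)tetradec-4-en-1-yl]hexahydro-1H-cyclopenta[c][1,2]oxazol-3-ol, via N-hydroxy amino ketone 24 (not isolated)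
Conditions: 2-(benzenesulfonyl)-3-phenyloxaziridine (1.05 equiv), CH2Cl2, −78 → 0 °C
Reagents that add atoms: 2-(benzenesulfonyl)-3-phenyloxaziridine, O=S(=O)(c1ccccc1)N1OC1c1ccccc1
Why: Electrophilic N-hydroxylation of a secondary amine by an N-sulfonyloxaziridine (oxygen-atom transfer to the most nucleophilic nitrogen, well ahead of the pyridines and the alkene), after which the hydroxylamine oxygen adds to the ketone (5-exo-trig) to give the cis-fused hemiketal, a form that also shields it from over-oxidation to a nitrone.

Step 12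
Reactants: 25 (3aS,6aR)-3-[8-(pyridin-3-yl)octyl]-1-[(4Z)-14-(pyridin-3-yl)tetradec-4-en-1-yl]hexahydro-1H-cyclopenta[c][1,2]oxazol-3-ol
Product: 26 (3S,3aS,6aR)-3-[8-(pyridin-3-yl)octyl]-1-[(4Z)-14-(pyridin-3-yl)tetradec-4-en-1-yl]hexahydro-1H-cyclopenta[c][1,2]oxazole
Conditions: Et3SiH, TFA, CH2Cl2, −20 °C → rt; aq NaHCO3
Reagents that add atoms: none
Why: Ionic hydrogenation (silane reductive etherification of a cyclic hemiketal), in which acid ionizes the hemiketal to the N-alkoxy oxocarbenium ion and Et3SiH should deliver hydride to the convex face of the cis-fused bicycle, the face carrying H3a and H6a, which places H3 cis to both and the octyl chain on the concave face, i.e. (3S).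

Compound list
1 | cyclopentene | C1=CCCC1 | starting material
2 | chlorosulfonyl isocyanate | O=C=NS(=O)(=O)Cl | starting material
3 | rac-cis-7-oxo-6-azabicyclo[3.2.0]heptane-6-sulfonyl chloride (racemate, both enantiomers written) | ClS(=O)(=O)N1C(=O)[C@H]2CCC[C@H]21.ClS(=O)(=O)N1C(=O)[C@@H]2CCC[C@@H]21 | intermediate (not isolated)
4 | rac-cis-6-azabicyclo[3.2.0]heptan-7-one (racemate, both enantiomers written) | N1C(=O)[C@H]2CCC[C@H]21.N1C(=O)[C@@H]2CCC[C@@H]21 | intermediate
5 | (1S,5R)-6-azabicyclo[3.2.0]heptan-7-one | N1C(=O)[C@H]2CCC[C@H]21 | intermediate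
6 | tert-butyl (1S,5R)-7-oxo-6-azabicyclo[3.2.0]heptane-6-carboxylate | CC(C)(C)OC(=O)N1C(=O)[C@H]2CCC[C@H]21 | intermediate
7 | 3-methylpyridine | Cc1cccnc1 | starting material
8 | 1,7-dibromoheptane | BrCCCCCCCBr | starting material
9 | (pyridin-3-ylmethyl)lithium | [Li]Cc1cccnc1 | intermediate (not isolated)
10 | 3-(8-bromooctyl)pyridine | BrCCCCCCCCc1cccnc1 | intermediate
11 | [8-(pyridin-3-yl)octyl]magnesium bromide | Br[Mg]CCCCCCCCc1cccnc1 | intermediate (not isolated)
12 | tert-butyl N-[(1R,2S)-2-[9-(pyridin-3-yl)nonanoyl]cyclopentyl]carbamate | CC(C)(C)OC(=O)N[C@@H]1CCC[C@@H]1C(=O)CCCCCCCCc1cccnc1 | intermediate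
13 | pent-4-yn-1-ol | OCCCC#C | starting material
14 | 9-bromonon-1-ene | BrCCCCCCCC=C | starting material
15 | dilithium salt of pent-4-yn-1-ol (O-lithio, C-lithio) | [Li]OCCCC#C[Li] | intermediate (not isolated)
16 | tetradec-13-en-4-yn-1-ol | OCCCC#CCCCCCCCC=C | intermediate
17 | 3-bromopyridine | Brc1cccnc1 | starting material
18 | 9-{[14-(9-borabicyclo[3.3.1]nonan-9-yl)tetradec-4-yn-1-yl]oxy}-9-borabicyclo[3.3.1]nonane | B1(OCCCC#CCCCCCCCCCB2C3CCCC2CCC3)C2CCCC1CCC2 | intermediate (not isolated)
19 | 14-(pyridin-3-yl)tetradec-4-yn-1-ol | OCCCC#CCCCCCCCCCc1cccnc1 | intermediate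
20 | (4Z)-14-(pyridin-3-yl)tetradec-4-en-1-ol | OCCC/C=C\CCCCCCCCCc1cccnc1 | intermediate
21 | (4Z)-14-(pyridin-3-yl)tetradec-4-enal | O=CCC/C=C\CCCCCCCCCc1cccnc1 | intermediate
22 | 1-[(1S,2R)-2-aminocyclopentyl]-9-(pyridin-3-yl)nonan-1-one (handled as its trifluoroacetate salt) | N[C@@H]1CCC[C@@H]1C(=O)CCCCCCCCc1cccnc1 | intermediate (not isolated)
23 | 1-[(1S,2R)-2-{[(4Z)-14-(pyridin-3-yl)tetradec-4-en-1-yl]amino}cyclopentyl]-9-(pyridin-3-yl)nonan-1-one | O=C(CCCCCCCCc1cccnc1)[C@H]1CCC[C@H]1NCCC/C=C\CCCCCCCCCc1cccnc1 | intermediate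
24 | 1-[(1S,2R)-2-{hydroxy[(4Z)-14-(pyridin-3-yl)tetradec-4-en-1-yl]amino}cyclopentyl]-9-(pyridin-3-yl)nonan-1-one | O=C(CCCCCCCCc1cccnc1)[C@H]1CCC[C@H]1N(O)CCC/C=C\CCCCCCCCCc1cccnc1 | intermediate (not isolated)
25 | (3aS,6aR)-3-[8-(pyridin-3-yl)octyl]-1-[(4Z)-14-(pyridin-3-yl)tetradec-4-en-1-yl]hexahydro-1H-cyclopenta[c][1,2]oxazol-3-ol (both C3 epimers, C3 left undefined) | C(=C/CCCN1OC(O)(CCCCCCCCc2cccnc2)[C@H]2CCC[C@H]21)/CCCCCCCCCc1cccnc1 | intermediate
26 | (3S,3aS,6aR)-3-[8-(pyridin-3-yl)octyl]-1-[(4Z)-14-(pyridin-3-yl)tetradec-4-en-1-yl]hexahydro-1H-cyclopenta[c][1,2]oxazole | C(=C/CCCN1O[C@@H](CCCCCCCCc2cccnc2)[C@H]2CCC[C@H]21)/CCCCCCCCCc1cccnc1 | target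

Total step count: 12.
Longest linear sequence: 7 steps (1 → 2 → 3 → 5 → 10 → 11 → 12; the C14 branch 6 → 7 → 8 → 9 → 10 → 11 → 12 is equally long).

Steps most likely to fail

Step 5, formation and single addition of the organomagnesium reagent. The bromide may alkylate its own pyridine nitrogen while magnesium inserts, the liberated ketone may take up a second equivalent of reagent, and the basic medium may enolize the ketone next to the ring (loss of the cis relationship or β-elimination of the carbamate). The fallback sets out from 6 and 10 and comes back at 12. Ethanethiol with catalytic base should open the N-Boc lactam 6 to S-ethyl (1S,2R)-2-[(tert-butoxycarbonyl)amino]cyclopentane-1-carbothioate F1. Zinc dust with LiCl in THF should convert 10 into [8-(pyridin-3-yl)octyl]zinc bromide F2. A palladium-catalysed thioester–organozinc (Fukuyama) coupling of F1 with F2 should then give ketone 12 under neutral conditions in which neither over-addition nor enolization is expected.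

Step 11, chemoselective oxygen transfer to the amine. Oxygen may also be transferred to the pyridine nitrogens, the hydroxylamine may be oxidized on to a nitrone before it cyclizes, or the sulfonylimine by-product may consume the amine. The fallback sets out from 23 and comes back at 25. Dibenzoyl peroxide with K2HPO4 in DMF should acyloxylate only the aliphatic nitrogen to give 1-[(1S,2R)-2-{(benzoyloxy)[(4Z)-14-(pyridin-3-yl)tetradec-4-en-1-yl]amino}cyclopentyl]-9-(pyridin-3-yl)nonan-1-one F3, in which the oxygen arrives capped and cannot be oxidized further. A short methanolysis (K2CO3, MeOH, 0 °C) should remove the benzoate, and the freed N–OH should close onto the ketone to give hemiketal 25.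

Step 12, ionization and face-selective hydride delivery. The polyprotonated substrate may ionize sluggishly, hydride may arrive with poor facial selectivity, or the acid may cleave the N–O bond. The fallback sets out from 12 and comes back at 26; it fixes C3 by reagent control and SN2 inversion instead of by facial bias. (S)-Me-CBS reduction of the ketone with excess borane (cyclopentyl as the large group, the pyridine–borane complex being broken on work-up) should give tert-butyl N-[(1R,2S)-2-[(1R)-1-hydroxy-9-(pyridin-3-yl)nonyl]cyclopentyl]carbamate F4. Boc removal and reductive amination with 21, as in step 10, should give (1R)-1-[(1S,2R)-2-{[(4Z)-14-(pyridin-3-yl)tetradec-4-en-1-yl]amino}cyclopentyl]-9-(pyridin-3-yl)nonan-1-ol F5. N-hydroxylation, as in step 11, should give (1R)-1-[(1S,2R)-2-{hydroxy[(4Z)-14-(pyridin-3-yl)tetradec-4-en-1-yl]amino}cyclopentyl]-9-(pyridin-3-yl)nonan-1-ol F6. A Mitsunobu-type cyclodehydration ((cyanomethylene)tributylphosphorane, toluene, heat) should then let the hydroxylamine oxygen displace the activated carbinol with inversion, giving target 26.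

Further compounds
F1 | step 5 | S-ethyl (1S,2R)-2-[(tert-butoxycarbonyl)amino]cyclopentane-1-carbothioate | CCSC(=O)[C@H]1CCC[C@H]1NC(=O)OC(C)(C)C
F2 | step 5 | [8-(pyridin-3-yl)octyl]zinc bromide | Br[Zn]CCCCCCCCc1cccnc1
F3 | step 11 | 1-[(1S,2R)-2-{(benzoyloxy)[(4Z)-14-(pyridin-3-yl)tetradec-4-en-1-yl]amino}cyclopentyl]-9-(pyridin-3-yl)nonan-1-one | O=C(CCCCCCCCc1cccnc1)[C@H]1CCC[C@H]1N(OC(=O)c1ccccc1)CCC/C=C\CCCCCCCCCc1cccnc1
F4 | step 12 | tert-butyl N-[(1R,2S)-2-[(1R)-1-hydroxy-9-(pyridin-3-yl)nonyl]cyclopentyl]carbamate | CC(C)(C)OC(=O)N[C@@H]1CCC[C@@H]1[C@H](O)CCCCCCCCc1cccnc1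
F5 | step 12 | (1R)-1-[(1S,2R)-2-{[(4Z)-14-(pyridin-3-yl)tetradec-4-en-1-yl]amino}cyclopentyl]-9-(pyridin-3-yl)nonan-1-ol | O[C@H](CCCCCCCCc1cccnc1)[C@H]1CCC[C@H]1NCCC/C=C\CCCCCCCCCc1cccnc1
F6 | step 12 | (1R)-1-[(1S,2R)-2-{hydroxy[(4Z)-14-(pyridin-3-yl)tetradec-4-en-1-yl]amino}cyclopentyl]-9-(pyridin-3-yl)nonan-1-ol | O[C@H](CCCCCCCCc1cccnc1)[C@H]1CCC[C@H]1N(O)CCC/C=C\CCCCCCCCCc1cccnc1
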